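**Retrosynthetic overview**

1. The strategy rests on ring B, the benzene ring of the dioxin. It carries three neighbouring aryl ether oxygens (B5–O–C9 and B6–O–C8 to ring D of the dibenzofuran, B1–O to ring A) between the hydroxyl carbons B2 and B4, with B3–H between those two. B2 and B4 therefore enter as formyl groups that activate B1 and B5 for SNAr and later become the hydroxyls by Dakin oxidation.
2. Key disconnection: all three aryl ether bonds of ring B in one pot, to 4,5,6-trifluoroisophthalaldehyde 15, dibenzofuranol 11 (C9–OH free, C8–O masked as 2-(trimethylsilyl)ethyl ether) and 3,5-dimethoxyphenol 3.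
3. Dibenzofuranol 11 comes from a diaryl ether (SNAr of 3 on 2), furan closure by palladium-catalysed direct arylation, and two formyl-to-hydroxyl sequences that place the C8 and C9 oxygens one after the other. Hub 15 comes from the dioxolane of 2,3,4-trifluorobenzaldehyde by lithiation next to fluorine and formylation.
4. Ring order: rings A, B, D and E are bought as benzenes; the furan ring closes in step 3 and the dioxin ring in step 10; double Dakin oxidation and BBr3 finish the route.

Key step: step 10

Remark: dibenzofuran atoms carry their usual locants (C1 to C9b); ring B is numbered B1 (O–ring A), B2, B3, B4, B5 (O–C9), B6 (O–C8). Compounds 1, 3 and 12 are assumed to be catalogue compounds.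

**Route**

Step 1
Reactants: 1 4-fluoro-2-methoxybenzaldehyde
Product: 2 5-bromo-4-fluoro-2-methoxybenzaldehyde
Conditions: Br2 (1.05 equiv), AcOH, 25 °C
Reagents that add atoms: bromine, BrBr
Why: Electrophilic aromatic bromination should go para to the methoxy group, the position that is also ortho to fluorine and meta to the formyl group.

Step 2
Reactants: 2 5-bromo-4-fluoro-2-methoxybenzaldehyde; 3 3,5-dimethoxyphenol
Product: 4 5-bromo-4-(3,5-dimethoxyphenoxy)-2-methoxybenzaldehyde
Conditions: K2CO3, DMF, 90 °C
Reagents that add atoms: none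
Why: SNAr of the phenoxide at the C–F bond para to the formyl group; the bromide is meta to the formyl group and should stay.

Step 3
Reactants: 4 5-bromo-4-(3,5-dimethoxyphenoxy)-2-methoxybenzaldehyde
Product: 5 1,3,7-trimethoxydibenzofuran-8-carbaldehyde
Conditions: Pd(OAc)2 (5 mol%), PCy3·HBF4 (10 mol%), K2CO3, DMA, 130 °C
Reagents that add atoms: none
Why: Palladium-catalysed intramolecular direct arylation of a 2-bromodiaryl ether (concerted metalation–deprotonation) closes the furan ring at either of the two equivalent C–H positions ortho to the ether oxygen of the symmetric 3,5-dimethoxyphenoxy ring.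

Step 4
Reactants: 5 1,3,7-trimethoxydibenzofuran-8-carbaldehyde
Product: 7 1,3,7-trimethoxydibenzofuran-8-ol, via aryl formate 6 (not isolated)
Conditions: mCPBA, CH2Cl2, 0 °C to rt; aq. NaHCO3 wash; K2CO3 (cat.), MeOH, rt
Reagents that add atoms: 3-chloroperoxybenzoic acid, O=C(OO)c1cccc(Cl)c1
Why: Baeyer–Villiger (Dakin-type) oxidation in which the aryl group migrates because it carries an ortho methoxy group and a para furan oxygen, followed by methanolysis of the formate.

Step 5
Reactants: 7 1,3,7-trimethoxydibenzofuran-8-ol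
Product: 8 8-hydroxy-1,3,7-trimethoxydibenzofuran-9-carbaldehyde
Conditions: MgCl2, Et3N, (CH2O)n, MeCN, reflux; aq. HCl work-up
Reagents that add atoms: formaldehyde (as paraformaldehyde), C=O
Why: Magnesium phenoxide-directed ortho-formylation (Casnati–Skattebøl) can only go to C9, because the other ortho position, C7, carries the methoxy group.

Step 6
Reactants: 8 8-hydroxy-1,3,7-trimethoxydibenzofuran-9-carbaldehyde
Product: 9 1,3,7-trimethoxy-8-[2-(trimethylsilyl)ethoxy]dibenzofuran-9-carbaldehyde
Conditions: 2-(trimethylsilyl)ethanol, PPh3, DIAD, THF, 0 °C to rt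
Reagents that add atoms: 2-(trimethylsilyl)ethanol, C[Si](C)(C)CCO
Why: Mitsunobu etherification of the acidic salicylaldehyde-type phenol with a primary alcohol puts the mask on the C8 oxygen while C9 still carries carbon, so the two oxygens cannot be confused.

Step 7
Reactants: 9 1,3,7-trimethoxy-8-[2-(trimethylsilyl)ethoxy]dibenzofuran-9-carbaldehyde
Product: 11 1,3,7-trimethoxy-8-[2-(trimethylsilyl)ethoxy]dibenzofuran-9-ol, via aryl formate 10 (not isolated)
Conditions: mCPBA, CH2Cl2, 0 °C to rt; aq. NaHCO3 wash; K2CO3 (cat.), MeOH, rt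
Reagents that add atoms: 3-chloroperoxybenzoic acid, O=C(OO)c1cccc(Cl)c1
Why: Baeyer–Villiger oxidation with aryl migration (ortho alkoxy group) and methanolysis of the formate; the silylethyl ether is inert to peracid and to carbonate in methanol.

Step 8
Reactants: 12 2,3,4-trifluorobenzaldehyde
Product: 13 2-(2,3,4-trifluorophenyl)-1,3-dioxolane
Conditions: ethylene glycol, TsOH·H2O (cat.), toluene, Dean–Stark reflux
Reagents that add atoms: ethylene glycol, OCCO
Why: Acid-catalysed acetalisation driven by azeotropic removal of water protects the formyl group against the amide base of the next step.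

Step 9
Reactants: 13 2-(2,3,4-trifluorophenyl)-1,3-dioxolane
Product: 15 4,5,6-trifluoroisophthalaldehyde, via formyl dioxolane 14 (not isolated)
Conditions: LiN(iPr)2, THF, −78 °C; DMF, −78 °C; then 3 M HCl, THF, 50 °C
Reagents that add atoms: N,N-dimethylformamide, CN(C)C=O; water, O
Why: Directed lithiation removes the only hydrogen next to a fluorine (C5), DMF formylates the aryllithium at −78 °C before lithium fluoride can be lost, and aqueous acid hydrolyses the dioxolane.

Step 10
Reactants: 11 1,3,7-trimethoxy-8-[2-(trimethylsilyl)ethoxy]dibenzofuran-9-ol; 15 4,5,6-trifluoroisophthalaldehyde; 3 3,5-dimethoxyphenol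
Product: 19 B2,B4-diformyl pentamethyl ether of the target skeleton, via monoaryl ether 16 (not isolated), via bis-aryl ether 17 (not isolated), via unmasked phenol 18 (not isolated)
Conditions: (a) Cs2CO3, DMSO, 20 °C, slow addition of the caesium salt of 11 to 15 (1.0 equiv); (b) 3 (1.0 equiv), Cs2CO3, 25–40 °C; (c) dilution to 0.01 M, CsF (4 equiv), 110 °C
Reagents that add atoms: none
Why: Three addition–elimination SNAr events through Meisenheimer intermediates run in sequence: the caesium phenoxide of 11 (the C9 oxygen, the only free ring D oxygen) takes one of the two equivalent fluorines that are ortho to one formyl group and para to the other (B5), 3,5-dimethoxyphenoxide takes the second such fluorine (B1), and fluoride then removes the 2-(trimethylsilyl)ethyl group as Me3SiF and ethene so that the C8 phenoxide displaces the central fluorine (B6). The closest known reactions are the stepwise substitution of 1,5-difluoro-2,4-dinitrobenzene by two different phenoxides and the synthesis of dibenzodioxins from catechols and ortho-difluoroarenes that carry one activating group. The dioxin ring closes as a six-membered ring by intramolecular attack of the phenoxide on the neighbouring C–F carbon, which is activated only inductively; it is therefore run last, hot and dilute, when no activated C–F bond is left for the phenoxide to attack in another molecule. No stereocenter is formed. Site selectivity on the hub follows from the activation pattern and from its symmetry about the B3–B6 axis, and the orientation of the dioxin is set by the mask, which cannot migrate and keeps the C8 oxygen silent while activated fluorines are present. Should the free C8 phenoxide shift the hub between the two oxygens through a spiro Meisenheimer intermediate (Smiles rearrangement) before it closes, the same orientation is still expected, because the other phenoxide would sit at C9 in the bay against the C1 methoxy oxygen and its closure would push the 3,5-dimethoxyphenoxy group into that bay, whereas the wanted closure places only a formyl group there.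

Step 11
Reactants: 19 B2,B4-diformyl pentamethyl ether of the target skeleton
Product: 21 B2,B4-dihydroxy pentamethyl ether of the target skeleton, via bis-formate 20 (not isolated)
Conditions: mCPBA (2.5 equiv), CH2Cl2, 0 °C to rt; aq. NaHCO3/Na2S2O3 wash; K2CO3 (cat.), MeOH, 0 °C, argon
Reagents that add atoms: 3-chloroperoxybenzoic acid, O=C(OO)c1cccc(Cl)c1
Why: Double Baeyer–Villiger (Dakin-type) oxidation, in which each formyl group has one aryl ether oxygen ortho and one para so that the aryl group should migrate, followed by methanolysis of both formates.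

Step 12
Reactants: 21 B2,B4-dihydroxy pentamethyl ether of the target skeleton
Product: 22 CNP0256302.0
Conditions: BBr3 (12 equiv), CH2Cl2, −78 °C to rt, argon; H2O quench at 0 °C
Reagents that add atoms: none
Why: BBr3 cleaves the five aryl methyl ethers by Lewis acid complexation and attack of bromide on the methyl groups, while the diaryl ether, dioxin and furan C–O bonds are not cleaved.

**Compound list**

1 | 4-fluoro-2-methoxybenzaldehyde | O=Cc1ccc(F)cc1OC | starting material
2 | 5-bromo-4-fluoro-2-methoxybenzaldehyde | O=Cc1cc(Br)c(F)cc1OC | intermediate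
3 | 3,5-dimethoxyphenol | COc1cc(O)cc(OC)c1 | starting material
4 | 5-bromo-4-(3,5-dimethoxyphenoxy)-2-methoxybenzaldehyde | O=Cc1cc(Br)c(Oc2cc(OC)cc(OC)c2)cc1OC | intermediate
5 | 1,3,7-trimethoxydibenzofuran-8-carbaldehyde | COc1cc(OC)c2c(c1)oc1cc(OC)c(C=O)cc12 | intermediate
6 | 1,3,7-trimethoxydibenzofuran-8-yl formate (not isolated) | COc1cc(OC)c2c(c1)oc1cc(OC)c(OC=O)cc12 | intermediate
7 | 1,3,7-trimethoxydibenzofuran-8-ol | COc1cc(OC)c2c(c1)oc1cc(OC)c(O)cc12 | intermediate
8 | 8-hydroxy-1,3,7-trimethoxydibenzofuran-9-carbaldehyde | COc1cc(OC)c2c(c1)oc1cc(OC)c(O)c(C=O)c12 | intermediate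
9 | 1,3,7-trimethoxy-8-[2-(trimethylsilyl)ethoxy]dibenzofuran-9-carbaldehyde | COc1cc(OC)c2c(c1)oc1cc(OC)c(OCC[Si](C)(C)C)c(C=O)c12 | intermediate
10 | 1,3,7-trimethoxy-8-[2-(trimethylsilyl)ethoxy]dibenzofuran-9-yl formate (not isolated) | COc1cc(OC)c2c(c1)oc1cc(OC)c(OCC[Si](C)(C)C)c(OC=O)c12 | intermediate
11 | 1,3,7-trimethoxy-8-[2-(trimethylsilyl)ethoxy]dibenzofuran-9-ol | COc1cc2oc3cc(OC)cc(OC)c3c2c(O)c1OCC[Si](C)(C)C | intermediate
12 | 2,3,4-trifluorobenzaldehyde | O=Cc1ccc(F)c(F)c1F | starting material
13 | 2-(2,3,4-trifluorophenyl)-1,3-dioxolane | Fc1ccc(C2OCCO2)c(F)c1F | intermediate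
14 | 5-(1,3-dioxolan-2-yl)-2,3,4-trifluorobenzaldehyde (not isolated) | O=Cc1cc(C2OCCO2)c(F)c(F)c1F | intermediate
15 | 4,5,6-trifluoroisophthalaldehyde | O=Cc1cc(C=O)c(F)c(F)c1F | intermediate
16 | 4,5-difluoro-6-({1,3,7-trimethoxy-8-[2-(trimethylsilyl)ethoxy]dibenzofuran-9-yl}oxy)isophthalaldehyde (not isolated) | COc1cc2oc3cc(OC)cc(OC)c3c2c(Oc2c(C=O)cc(C=O)c(F)c2F)c1OCC[Si](C)(C)C | intermediate
17 | 4-(3,5-dimethoxyphenoxy)-5-fluoro-6-({1,3,7-trimethoxy-8-[2-(trimethylsilyl)ethoxy]dibenzofuran-9-yl}oxy)isophthalaldehyde (not isolated) | COc1cc2oc3cc(OC)cc(OC)c3c2c(Oc2c(C=O)cc(C=O)c(Oc3cc(OC)cc(OC)c3)c2F)c1OCC[Si](C)(C)C | intermediate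
18 | 4-(3,5-dimethoxyphenoxy)-5-fluoro-6-[(8-hydroxy-1,3,7-trimethoxydibenzofuran-9-yl)oxy]isophthalaldehyde (not isolated, reacts as its caesium phenoxide) | COc1cc2oc3cc(OC)cc(OC)c3c2c(Oc2c(C=O)cc(C=O)c(Oc3cc(OC)cc(OC)c3)c2F)c1O | intermediate
19 | B2,B4-diformyl pentamethyl ether of the target skeleton (dioxin closed; 3,5-dimethoxyphenoxy at B1; methoxy at C1, C3 and C7 of the dibenzofuran) | COc1cc(OC)cc(Oc2c(C=O)cc(C=O)c3c2Oc2c(OC)cc4oc5cc(OC)cc(OC)c5c4c2O3)c1 | intermediate
20 | B2,B4-bis(formyloxy) pentamethyl ether of the target skeleton (not isolated) | COc1cc(OC)cc(Oc2c(OC=O)cc(OC=O)c3c2Oc2c(OC)cc4oc5cc(OC)cc(OC)c5c4c2O3)c1 | intermediate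
21 | B2,B4-dihydroxy pentamethyl ether of the target skeleton | COc1cc(OC)cc(Oc2c(O)cc(O)c3c2Oc2c(OC)cc4oc5cc(OC)cc(OC)c5c4c2O3)c1 | intermediate
22 | CNP0256302.0 | Oc1cc(O)cc(Oc2c(O)cc(O)c3c2Oc2c(O)cc4oc5cc(O)cc(O)c5c4c2O3)c1 | target

**Totals**

Total step count: 12. Longest linear sequence: 10 steps (steps 1 to 7, then 10 to 12); the hub branch (steps 8 and 9) joins at step 10.

**Steps most likely to fail**

Step 10. After the unmasking, the hub may shift from the C9 oxygen to the C8 oxygen through the spiro Meisenheimer intermediate faster than the dioxin closes. The orientation of the dioxin would then be decided by that equilibrium and not by the mask. Slow unmasking or slow closure at the central C–F bond, which is not activated by resonance, would also let ether exchange between molecules compete. The fallback sets out from 11 and comes back at 19; it switches the activation off before the C8 oxygen is freed and closes the ring at a C–Br bond with copper. The hub is replaced by 5-bromo-4,6-difluoroisophthalaldehyde F4, made as in steps 8 and 9 from 3-bromo-2,4-difluorobenzaldehyde (bought) F1: ethylene glycol and TsOH in refluxing toluene give 2-(3-bromo-2,4-difluorophenyl)-1,3-dioxolane F2, LiN(iPr)2 at −78 °C (short contact time, to avoid bromine migration) and DMF give 3-bromo-5-(1,3-dioxolan-2-yl)-2,4-difluorobenzaldehyde F3, and aqueous HCl gives F4. SNAr of the caesium salt of 11 on F4 (Cs2CO3, DMSO, 20 °C) should give the monoaryl ether bromide F5, and 3 with Cs2CO3 the bis-aryl ether bromide F6, which is isolated with the silylethyl group still in place. HC(OMe)3 and TsOH in MeOH turn both formyl groups into dimethyl acetals to give the bis-acetal F7, whose ring B can no longer support a Meisenheimer intermediate. TBAF in THF then frees the C8 phenol F8, and an intramolecular Ullmann etherification (CuI, 2,2,6,6-tetramethylheptane-3,5-dione, Cs2CO3, NMP, 110 °C) closes the dioxin to the cyclised bis-acetal F9. Aqueous HCl in THF returns the two formyl groups and gives 19.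

Step 5. The formylation has to build a hydroxymethyl and then a formyl group at C9, in the bay next to the C1 methoxy group, and may stall there or return 7. The fallback sets out from 4 and comes back at 9; it introduces this carbon before the furan ring exists. Baeyer–Villiger oxidation of 4 (mCPBA, CH2Cl2) gives 5-bromo-4-(3,5-dimethoxyphenoxy)-2-methoxyphenyl formate F10, and methanolysis (K2CO3, MeOH) gives 5-bromo-4-(3,5-dimethoxyphenoxy)-2-methoxyphenol F11. The same MgCl2, Et3N and paraformaldehyde formylation, now on a single benzene ring, should give 6-bromo-5-(3,5-dimethoxyphenoxy)-2-hydroxy-3-methoxybenzaldehyde F12. Mitsunobu reaction with 2-(trimethylsilyl)ethanol gives 6-bromo-5-(3,5-dimethoxyphenoxy)-3-methoxy-2-[2-(trimethylsilyl)ethoxy]benzaldehyde F13, and the direct arylation conditions of step 3 close the furan ring last and give 9.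

Step 11. In the peracid adduct of each formyl group the hydride may migrate instead of the aryl group, because ring B still carries a second carbonyl group, and carboxylic acids would result. The fallback sets out from 19 and comes back at 21; it replaces the formyl hydrogen by a methyl group so that only aryl migration can lead on. MeMgBr in THF at −78 °C gives the bis(1-hydroxyethyl) compound F14 (mixture of diastereomers), Dess–Martin periodinane gives the B2,B4-diacetyl compound F15, and Baeyer–Villiger oxidation (mCPBA, catalytic TFA, CH2Cl2) gives the B2,B4-diacetate F16. Methanolysis (K2CO3, MeOH, argon) then gives 21.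

**Further compounds**

F1 | step 10 | 3-bromo-2,4-difluorobenzaldehyde (bought) | O=Cc1ccc(F)c(Br)c1F
F2 | step 10 | 2-(3-bromo-2,4-difluorophenyl)-1,3-dioxolane | Fc1ccc(C2OCCO2)c(F)c1Br
F3 | step 10 | 3-bromo-5-(1,3-dioxolan-2-yl)-2,4-difluorobenzaldehyde | O=Cc1cc(C2OCCO2)c(F)c(Br)c1F
F4 | step 10 | 5-bromo-4,6-difluoroisophthalaldehyde | O=Cc1cc(C=O)c(F)c(Br)c1F
F5 | step 10 | 5-bromo-4-fluoro-6-({1,3,7-trimethoxy-8-[2-(trimethylsilyl)ethoxy]dibenzofuran-9-yl}oxy)isophthalaldehyde | COc1cc2oc3cc(OC)cc(OC)c3c2c(Oc2c(C=O)cc(C=O)c(F)c2Br)c1OCC[Si](C)(C)C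
F6 | step 10 | 5-bromo-4-(3,5-dimethoxyphenoxy)-6-({1,3,7-trimethoxy-8-[2-(trimethylsilyl)ethoxy]dibenzofuran-9-yl}oxy)isophthalaldehyde | COc1cc2oc3cc(OC)cc(OC)c3c2c(Oc2c(C=O)cc(C=O)c(Oc3cc(OC)cc(OC)c3)c2Br)c1OCC[Si](C)(C)C
F7 | step 10 | bis(dimethyl acetal) of F6 | COc1cc2oc3cc(OC)cc(OC)c3c2c(Oc2c(C(OC)OC)cc(C(OC)OC)c(Oc3cc(OC)cc(OC)c3)c2Br)c1OCC[Si](C)(C)C
F8 | step 10 | C8 phenol from F7 (silylethyl group removed) | COc1cc2oc3cc(OC)cc(OC)c3c2c(Oc2c(C(OC)OC)cc(C(OC)OC)c(Oc3cc(OC)cc(OC)c3)c2Br)c1O
F9 | step 10 | bis(dimethyl acetal) of 19 | COc1cc(OC)cc(Oc2c(C(OC)OC)cc(C(OC)OC)c3c2Oc2c(OC)cc4oc5cc(OC)cc(OC)c5c4c2O3)c1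
F10 | step 5 | 5-bromo-4-(3,5-dimethoxyphenoxy)-2-methoxyphenyl formate | COc1cc(Oc2cc(OC)cc(OC)c2)c(Br)cc1OC=O
F11 | step 5 | 5-bromo-4-(3,5-dimethoxyphenoxy)-2-methoxyphenol | COc1cc(Oc2cc(OC)cc(OC)c2)c(Br)cc1O
F12 | step 5 | 6-bromo-5-(3,5-dimethoxyphenoxy)-2-hydroxy-3-methoxybenzaldehyde | COc1cc(Oc2cc(OC)cc(OC)c2)c(Br)c(C=O)c1O
F13 | step 5 | 6-bromo-5-(3,5-dimethoxyphenoxy)-3-methoxy-2-[2-(trimethylsilyl)ethoxy]benzaldehyde | COc1cc(Oc2cc(OC)cc(OC)c2)c(Br)c(C=O)c1OCC[Si](C)(C)C
F14 | step 11 | B2,B4-bis(1-hydroxyethyl) analogue of 19 (mixture of diastereomers) | COc1cc(OC)cc(Oc2c(C(C)O)cc(C(C)O)c3c2Oc2c(OC)cc4oc5cc(OC)cc(OC)c5c4c2O3)c1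
F15 | step 11 | B2,B4-diacetyl analogue of 19 | COc1cc(OC)cc(Oc2c(C(C)=O)cc(C(C)=O)c3c2Oc2c(OC)cc4oc5cc(OC)cc(OC)c5c4c2O3)c1
F16 | step 11 | B2,B4-diacetate of 21 | COc1cc(OC)cc(Oc2c(OC(C)=O)cc(OC(C)=O)c3c2Oc2c(OC)cc4oc5cc(OC)cc(OC)c5c4c2O3)c1
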